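The plan hinges on stripping both carbon substituents from the crowded C7–C8 edge of the tetralin arene (C1 i-Pr, C4 Me, C5/C6 oxygens). C7 (CHO) and C8 (joined to pyranone C3') are neighbouring, carbon-bearing ring atoms flanked by the C6 oxygen. This 1,2-pattern maps onto the two halves of one malonate split across a C7≡C8 aryne. In a single operation CH2CO2Me lands on C8 and CO2Me on C7, and no lasting ring is closed. The precursor is the trans-(1R,4S)-5,6-dimethoxytetralin carrying OTf at C7 and SiMe3 at C8. The pyranone is later grown from the C8 acetate arm, so two rings are never coupled.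

Key step: step 12

Assumption: the hindered C8–C3' axis is not assigned in the target structure and is treated as stereochemically undefined. Tetralin numbering (C1 i-Pr, C4 Me) is kept for all bicyclic and tricyclic compounds.

Step 1
Reactants: 1 4-hydroxy-2,3-dimethoxybenzaldehyde
Product: 2 4-(benzyloxy)-2,3-dimethoxybenzaldehyde
Conditions: BnBr, K2CO3, DMF, rt
Reagents that add atoms: benzyl bromide, BrCc1ccccc1
Why: Williamson etherification of the only phenol masks the future C7 oxygen with a group that stays distinguishable from the two methyl ethers.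

Step 2
Reactants: 2 4-(benzyloxy)-2,3-dimethoxybenzaldehyde
Product: 3 1-[4-(benzyloxy)-2,3-dimethoxyphenyl]ethanol (racemic)
Conditions: MeMgBr, THF, 0 °C
Reagents that add atoms: methylmagnesium bromide, C[Mg]Br
Why: Grignard 1,2-addition to the aldehyde brings in the carbon that becomes the C4 methyl group; the carbinol centre is racemic and is erased in step 3.

Step 3
Reactants: 3 1-[4-(benzyloxy)-2,3-dimethoxyphenyl]ethanol
Product: 4 1-[4-(benzyloxy)-2,3-dimethoxyphenyl]ethanone
Conditions: MnO2, CH2Cl2, rt
Reagents that add atoms: none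
Why: Heterogeneous MnO2 oxidation is selective for the electron-rich benzylic alcohol and should give the aryl methyl ketone without touching the benzyl or methyl ethers.

Step 4
Reactants: 4 1-[4-(benzyloxy)-2,3-dimethoxyphenyl]ethanone; 5 (2-carboxyethyl)triphenylphosphonium bromide
Product: 7 (E)-4-[4-(benzyloxy)-2,3-dimethoxyphenyl]pent-3-enoic acid, via carboxylate ylide 6 (not isolated)
Conditions: NaN(SiMe3)2 (2.2 equiv), THF, 0 °C to reflux; then 1 M HCl
Reagents that add atoms: none
Why: Wittig olefination with the carboxylate-bearing ylide attaches the three remaining ring carbons (C3, C2, C1) in one step; anionic ylides of this kind favour the E alkene, and the free acid allows the minor Z isomer to be removed by crystallisation.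

Step 5
Reactants: 7 (E)-4-[4-(benzyloxy)-2,3-dimethoxyphenyl]pent-3-enoic acid
Product: 8 (S)-4-[4-(benzyloxy)-2,3-dimethoxyphenyl]pentanoic acid
Conditions: [Ir(cod)(SIPHOX)]BArF (1 mol%), H2 (6 bar), Et3N (0.5 equiv), MeOH, rt
Reagents that add atoms: none
Why: Carboxylate-directed iridium-catalysed asymmetric hydrogenation of a β,γ-unsaturated acid, in which the spiro phosphine–oxazoline ligand selects the alkene face and should set C4 as S (the ligand antipode is chosen accordingly).

Step 6
Reactants: 8 (S)-4-[4-(benzyloxy)-2,3-dimethoxyphenyl]pentanoic acid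
Product: 10 (4S)-7-(benzyloxy)-5,6-dimethoxy-4-methyl-3,4-dihydronaphthalen-1(2H)-one, via mixed anhydride 9 (not isolated)
Conditions: (CF3CO)2O, CF3CO2H, CH2Cl2, 0 °C to rt
Reagents that add atoms: none
Why: Intramolecular Friedel–Crafts acylation through the mixed anhydride can only close at the free position ortho to the side chain (future C8a), which is para to the C6 methoxy group; the C4 stereocentre is not involved.

Step 7
Reactants: 10 (4S)-7-(benzyloxy)-5,6-dimethoxy-4-methyl-3,4-dihydronaphthalen-1(2H)-one; 11 isopropylmagnesium chloride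
Product: 13 (4S)-7-(benzyloxy)-1-isopropyl-5,6-dimethoxy-4-methyl-3,4-dihydronaphthalene, via tertiary alcohol 12 (not isolated)
Conditions: iPrMgCl, LaCl3·2LiCl (30 mol%), THF, 0 °C; then 2 M HCl, rt
Reagents that add atoms: none
Why: Lanthanum-assisted Grignard 1,2-addition suppresses enolisation and reduction of the tetralone, and the tertiary p-alkoxybenzylic alcohol loses water on the acid quench (E1) toward the ring, because an exocyclic tetrasubstituted alkene would clash with the C8 hydrogen.

Step 8
Reactants: 13 (4S)-7-(benzyloxy)-1-isopropyl-5,6-dimethoxy-4-methyl-3,4-dihydronaphthalene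
Product: 14 (1R,4S)-7-(benzyloxy)-1-isopropyl-5,6-dimethoxy-4-methyltetralin (trans)
Conditions: [Ir(cod)(PHOX)]BArF (2 mol%), H2 (50 bar), CH2Cl2, rt
Reagents that add atoms: none
Why: Iridium–phosphine-oxazoline asymmetric hydrogenation of an unfunctionalised trisubstituted alkene, a reaction type established for 1-alkyl-3,4-dihydronaphthalenes, sets C1 as R under catalyst control; the ligand antipode is chosen to deliver hydrogen to the face that carries the C4 methyl group, which makes the two alkyl groups trans.

Step 9
Reactants: 14 (1R,4S)-7-(benzyloxy)-1-isopropyl-5,6-dimethoxy-4-methyltetralin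
Product: 15 (1R,4S)-1-isopropyl-5,6-dimethoxy-4-methyltetralin-7-ol
Conditions: H2 (1 bar), Pd/C, EtOAc–MeOH, rt
Reagents that add atoms: none
Why: Catalytic hydrogenolysis cleaves only the benzyl ether, since the methyl ethers and the two benzylic stereocentres are inert to H2 over Pd/C.

Step 10
Reactants: 15 (1R,4S)-1-isopropyl-5,6-dimethoxy-4-methyltetralin-7-ol
Product: 16 (1R,4S)-8-bromo-1-isopropyl-5,6-dimethoxy-4-methyltetralin-7-ol
Conditions: NBS, MeCN, 0 °C, dark
Reagents that add atoms: N-bromosuccinimide, O=C1CCC(=O)N1Br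
Why: Electrophilic aromatic bromination has a single possible site, because C8 is the only arene C–H left and lies ortho to the activating phenol; polar solvent, low temperature and darkness disfavour radical benzylic bromination.

Step 11
Reactants: 16 (1R,4S)-8-bromo-1-isopropyl-5,6-dimethoxy-4-methyltetralin-7-ol
Product: 19 (1R,4S)-1-isopropyl-5,6-dimethoxy-4-methyl-8-(trimethylsilyl)tetralin-7-yl trifluoromethanesulfonate, via silyl ether 17 (not isolated), via lithium phenoxide 18 (not isolated)
Conditions: HN(SiMe3)2, THF, 65 °C, then evaporate; n-BuLi, THF, −78 °C; Tf2O, −78 to 0 °C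
Reagents that add atoms: hexamethyldisilazane, C[Si](C)(C)N[Si](C)(C)C; trifluoromethanesulfonic anhydride, O=S(=O)(OS(=O)(=O)C(F)(F)F)C(F)(F)F
Why: O-Silylation, bromine–lithium exchange and retro-Brook (1,3 O-to-C) silyl migration move SiMe3 onto C8, and the phenoxide released is trapped as the triflate, the standard sequence from an o-bromophenol to an o-silylaryl triflate.

Step 12
Reactants: 19 (1R,4S)-1-isopropyl-5,6-dimethoxy-4-methyl-8-(trimethylsilyl)tetralin-7-yl trifluoromethanesulfonate; 20 dimethyl malonate
Product: 23 methyl (1R,4S)-1-isopropyl-5,6-dimethoxy-8-(2-methoxy-2-oxoethyl)-4-methyltetralin-7-carboxylate (tetralin homophthalate), via aryne 21 (not isolated), via benzocyclobutenoxide 22 (not isolated)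
Conditions: CsF (3 equiv), 20 (3 equiv), MeCN, 60 °C, slow addition of 19
Reagents that add atoms: none
Why: Fluoride removes the C8 silyl group and triflate leaves from C7 to give aryne 21; the malonate anion adds through carbon to C8, the C7 aryl anion so formed closes onto one ester carbonyl to give benzocyclobutenoxide 22, and its fragmentation leaves CO2Me on C7 and an ester-stabilised C8 benzylic anion that is protonated by fresh malonate. The closest known reaction type is the fluoride-induced acyl-alkylation of arynes, that is σ-insertion into the C–C bond of malonates and β-keto esters, which is established for 3-methoxyarynes. No ring of product 23 is closed: the only ring formed is the transient four-membered one (4-exo-trig attack of the aryl anion on the ester), and it reopens in the same flask. No stereocentre is created, and C1 and C4 carry no hydrogen that is acidic under these weakly basic conditions. The step needs attack at C8 rather than C7, which the C6 methoxy group should secure because its inductive pull polarises and distorts the triple bond so that negative charge builds up at C7 next to the C–O bond. The steric counter-bias is limited because peri strain keeps the C1 isopropyl group pseudoaxial, so only the C1 hydrogen lies in the arene plane along which the nucleophile approaches C8, and excess malonate should suppress a second arylation of 23.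

Step 13
Reactants: 23 tetralin homophthalate
Product: 24 2-[(1R,4S)-1-isopropyl-5,6-dimethoxy-7-(methoxycarbonyl)-4-methyltetralin-8-yl]acetic acid
Conditions: LiOH (1.5 equiv), THF–MeOH–H2O, rt; then 1 M HCl
Reagents that add atoms: lithium hydroxide, [Li+].[OH-]
Why: Chemoselective saponification, in which the aliphatic ester is hydrolysed while the C7 benzoate, substituted at both ortho positions, resists hydroxide at room temperature.

Step 14
Reactants: 24 2-[(1R,4S)-1-isopropyl-5,6-dimethoxy-7-(methoxycarbonyl)-4-methyltetralin-8-yl]acetic acid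
Product: 26 tricyclic isochroman-3-one (1R,4S; lactone bridge C7–CH2–O–C(=O)–CH2–C8), via hydroxy acid 25 (not isolated)
Conditions: LiEt3BH (4 equiv), THF, 0 °C to rt; then 2 M HCl, rt
Reagents that add atoms: none
Why: LiEt3BH first turns the acid into an unreactive lithium carboxylate and then reduces the remaining ester to the benzylic alcohol (hydride reduction of a half-ester), and acid closes the hydroxy acid to the six-membered lactone, which masks the C7 CH2OH, keeps the C8 arm at the acid level and avoids a diol that would over-oxidise through its lactol.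

Step 15
Reactants: 26 tricyclic isochroman-3-one
Product: 28 α-acetyl lactone (acetyl on the CH between C8 and the lactone C=O), via lithium enolate 27 (not isolated)
Conditions: LiN(SiMe3)2 (2.2 equiv), THF, −78 °C; AcCl (1.1 equiv); then 1 M HCl
Reagents that add atoms: acetyl chloride, CC(=O)Cl
Why: Crossed Claisen-type C-acylation of the lactone enolate, whose faces are open because the ring holds the arene coplanar; the second equivalent of base stores the more acidic β-keto lactone as its enolate, and the new α-centre is configurationally labile and disappears in step 18.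

Step 16
Reactants: 29 (E)-3,4-dimethoxycinnamic acid
Product: 31 (E)-3-(3,4-dimethoxyphenyl)-N-methoxy-N-methylacrylamide, via acyl imidazole 30 (not isolated)
Conditions: 1,1'-carbonyldiimidazole, CH2Cl2, rt; MeNH(OMe)·HCl, rt
Reagents that add atoms: N,O-dimethylhydroxylamine hydrochloride, CNOC.Cl
Why: Carboxyl activation as the acyl imidazole followed by aminolysis is a standard amide synthesis that leaves the E alkene untouched.

Step 17
Reactants: 28 α-acetyl lactone; 31 (E)-3-(3,4-dimethoxyphenyl)-N-methoxy-N-methylacrylamide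
Product: 33 triketide lactone (28 extended at the acetyl CH3 by the (E)-3,4-dimethoxycinnamoyl group), via dilithio dianion 32 (not isolated)
Conditions: LiN(iPr)2 (3 equiv), THF, −78 to 0 °C; 31, −78 to 0 °C; then 1 M HCl
Reagents that add atoms: none
Why: γ-Acylation of a β-keto ester dianion (Claisen-type), in which the terminal carbanion is the more reactive site and adds 1,2 to the N-methoxy-N-methylamide, whose chelated tetrahedral adduct survives until the quench and so prevents over-addition.

Step 18
Reactants: 33 triketide lactone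
Product: 34 3-[(1R,4S)-7-(hydroxymethyl)-1-isopropyl-5,6-dimethoxy-4-methyltetralin-8-yl]-4-hydroxy-6-[(E)-3,4-dimethoxystyryl]-2H-pyran-2-one
Conditions: DBU (2 equiv), toluene, 80 °C; then 1 M HCl wash
Reagents that add atoms: none
Why: Base-induced lactonisation of a 3,5-dioxo ester to a 4-hydroxy-2-pyranone, in which the distal enolate oxygen attacks the lactone carbonyl and expels the benzylic alkoxide, driven by formation of the acidic conjugated pyranone (held as its DBU salt) and by relief of the crowding between the fused lactone and C1.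

Step 19
Reactants: 34 hydroxymethyl pyranone
Product: 35 (1R,4S)-8-{4-hydroxy-6-[(E)-3,4-dimethoxystyryl]-2-oxo-2H-pyran-3-yl}-1-isopropyl-5,6-dimethoxy-4-methyltetralin-7-carbaldehyde (tetra-O-methylheimiomycin B)
Conditions: MnO2 (20 equiv), CH2Cl2, rt
Reagents that add atoms: none
Why: MnO2 oxidation of the electron-rich benzylic alcohol should stop at the aldehyde, while the pyranone enol, the styryl diene and the methyl ethers are not affected.

Step 20
Reactants: 35 tetra-O-methylheimiomycin B
Product: 36 heimiomycin B
Conditions: BBr3 (12 equiv), CH2Cl2, −78 °C to rt; then H2O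
Reagents that add atoms: none
Why: Lewis-acid ether cleavage with BBr3 removes all four aryl methyl groups (the C6 one assisted by chelation to the aldehyde), a reaction type proven on o-methoxybenzaldehydes and on styrylpyranone methyl ethers, and hydrolysis of the borates releases both catechols without touching C1, C4 or the E alkene.

Compound list
1 | 4-hydroxy-2,3-dimethoxybenzaldehyde | COc1c(O)ccc(C=O)c1OC | starting material
2 | 4-(benzyloxy)-2,3-dimethoxybenzaldehyde | COc1c(OCc2ccccc2)ccc(C=O)c1OC | intermediate
3 | 1-[4-(benzyloxy)-2,3-dimethoxyphenyl]ethanol (racemic) | COc1c(OCc2ccccc2)ccc(C(C)O)c1OC | intermediate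
4 | 1-[4-(benzyloxy)-2,3-dimethoxyphenyl]ethanone | COc1c(OCc2ccccc2)ccc(C(C)=O)c1OC | intermediate
5 | (2-carboxyethyl)triphenylphosphonium bromide | OC(=O)CC[P+](c1ccccc1)(c1ccccc1)c1ccccc1.[Br-] | starting material
6 | sodium 3-(triphenylphosphoranylidene)propanoate (carboxylate ylide) | [Na+].[O-]C(=O)CC=P(c1ccccc1)(c1ccccc1)c1ccccc1 | intermediate
7 | (E)-4-[4-(benzyloxy)-2,3-dimethoxyphenyl]pent-3-enoic acid | C/C(=C\CC(=O)O)c1ccc(OCc2ccccc2)c(OC)c1OC | intermediate
8 | (S)-4-[4-(benzyloxy)-2,3-dimethoxyphenyl]pentanoic acid | OC(=O)CC[C@H](C)c1ccc(OCc2ccccc2)c(OC)c1OC | intermediate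
9 | mixed trifluoroacetic anhydride of acid 8 | O=C(CC[C@H](C)c1ccc(OCc2ccccc2)c(OC)c1OC)OC(=O)C(F)(F)F | intermediate
10 | (4S)-7-(benzyloxy)-5,6-dimethoxy-4-methyl-3,4-dihydronaphthalen-1(2H)-one | O=C1CC[C@H](C)c2c(OC)c(OC)c(OCc3ccccc3)cc21 | intermediate
11 | isopropylmagnesium chloride | CC(C)[Mg]Cl | starting material
12 | (4S)-7-(benzyloxy)-1-isopropyl-5,6-dimethoxy-4-methyltetralin-1-ol (C1 epimers) | CC(C)C1(O)CC[C@H](C)c2c(OC)c(OC)c(OCc3ccccc3)cc21 | intermediate
13 | (4S)-7-(benzyloxy)-1-isopropyl-5,6-dimethoxy-4-methyl-3,4-dihydronaphthalene | CC(C)C1=CC[C@H](C)c2c(OC)c(OC)c(OCc3ccccc3)cc21 | intermediate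
14 | (1R,4S)-7-(benzyloxy)-1-isopropyl-5,6-dimethoxy-4-methyltetralin (trans) | CC(C)[C@H]1CC[C@H](C)c2c(OC)c(OC)c(OCc3ccccc3)cc21 | intermediate
15 | (1R,4S)-1-isopropyl-5,6-dimethoxy-4-methyltetralin-7-ol | CC(C)[C@H]1CC[C@H](C)c2c(OC)c(OC)c(O)cc21 | intermediate
16 | (1R,4S)-8-bromo-1-isopropyl-5,6-dimethoxy-4-methyltetralin-7-ol | CC(C)[C@H]1CC[C@H](C)c2c(OC)c(OC)c(O)c(Br)c21 | intermediate
17 | O-trimethylsilyl ether of bromophenol 16 | CC(C)[C@H]1CC[C@H](C)c2c(OC)c(OC)c(O[Si](C)(C)C)c(Br)c21 | intermediate
18 | lithium (1R,4S)-1-isopropyl-5,6-dimethoxy-4-methyl-8-(trimethylsilyl)tetralin-7-olate | [Li+].CC(C)[C@H]1CC[C@H](C)c2c(OC)c(OC)c([O-])c([Si](C)(C)C)c21 | intermediate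
19 | (1R,4S)-1-isopropyl-5,6-dimethoxy-4-methyl-8-(trimethylsilyl)tetralin-7-yl trifluoromethanesulfonate | CC(C)[C@H]1CC[C@H](C)c2c(OC)c(OC)c(OS(=O)(=O)C(F)(F)F)c([Si](C)(C)C)c21 | intermediate
20 | dimethyl malonate | COC(=O)CC(=O)OC | starting material
21 | (1R,4S)-7,8-didehydro-1-isopropyl-5,6-dimethoxy-4-methyltetralin (C7≡C8 aryne) | CC(C)[C@H]1CC[C@H](C)C2=C1C#CC(OC)=C2OC | intermediate
22 | caesium benzocyclobutenoxide (four-membered ring C7–C(O−)(OMe)–CH(CO2Me)–C8) | [Cs+].CC(C)[C@H]1CC[C@H](C)c2c(OC)c(OC)c3c(C(C(=O)OC)C3([O-])OC)c21 | intermediate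
23 | methyl (1R,4S)-1-isopropyl-5,6-dimethoxy-8-(2-methoxy-2-oxoethyl)-4-methyltetralin-7-carboxylate | CC(C)[C@H]1CC[C@H](C)c2c(OC)c(OC)c(C(=O)OC)c(CC(=O)OC)c21 | intermediate
24 | 2-[(1R,4S)-1-isopropyl-5,6-dimethoxy-7-(methoxycarbonyl)-4-methyltetralin-8-yl]acetic acid | CC(C)[C@H]1CC[C@H](C)c2c(OC)c(OC)c(C(=O)OC)c(CC(=O)O)c21 | intermediate
25 | 2-[(1R,4S)-7-(hydroxymethyl)-1-isopropyl-5,6-dimethoxy-4-methyltetralin-8-yl]acetic acid | CC(C)[C@H]1CC[C@H](C)c2c(OC)c(OC)c(CO)c(CC(=O)O)c21 | intermediate
26 | tricyclic isochroman-3-one (lactone bridge C7–CH2–O–C(=O)–CH2–C8) | CC(C)[C@H]1CC[C@H](C)c2c(OC)c(OC)c3c(CC(=O)OC3)c21 | intermediate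
27 | lithium enolate of lactone 26 | [Li+].CC(C)[C@H]1CC[C@H](C)c2c(OC)c(OC)c3c(C=C([O-])OC3)c21 | intermediate
28 | α-acetyl lactone (α-centre labile) | CC(C)[C@H]1CC[C@H](C)c2c(OC)c(OC)c3c(C(C(C)=O)C(=O)OC3)c21 | intermediate
29 | (E)-3,4-dimethoxycinnamic acid | COc1ccc(/C=C/C(=O)O)cc1OC | starting material
30 | (E)-1-[3-(3,4-dimethoxyphenyl)acryloyl]imidazole | COc1ccc(/C=C/C(=O)n2ccnc2)cc1OC | intermediate
31 | (E)-3-(3,4-dimethoxyphenyl)-N-methoxy-N-methylacrylamide | COc1ccc(/C=C/C(=O)N(C)OC)cc1OC | intermediate
32 | dilithio dianion of 28 | [Li+].[Li+].CC(C)[C@H]1CC[C@H](C)c2c(OC)c(OC)c3c(C(C(=C)[O-])=C([O-])OC3)c21 | intermediate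
33 | triketide lactone | CC(C)[C@H]1CC[C@H](C)c2c(OC)c(OC)c3c(C(C(=O)CC(=O)/C=C/c4ccc(OC)c(OC)c4)C(=O)OC3)c21 | intermediate
34 | 3-[(1R,4S)-7-(hydroxymethyl)-1-isopropyl-5,6-dimethoxy-4-methyltetralin-8-yl]-4-hydroxy-6-[(E)-3,4-dimethoxystyryl]-2H-pyran-2-one | CC(C)[C@H]1CC[C@H](C)c2c(OC)c(OC)c(CO)c(-c3c(O)cc(/C=C/c4ccc(OC)c(OC)c4)oc3=O)c21 | intermediate
35 | tetra-O-methylheimiomycin B | CC(C)[C@H]1CC[C@H](C)c2c(OC)c(OC)c(C=O)c(-c3c(O)cc(/C=C/c4ccc(OC)c(OC)c4)oc3=O)c21 | intermediate
36 | heimiomycin B | CC(C)[C@H]1CC[C@H](C)c2c(O)c(O)c(C=O)c(-c3c(O)cc(/C=C/c4ccc(O)c(O)c4)oc3=O)c21 | target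

Total step count: 20. Longest linear sequence: 19 (steps 1–15 and 17–20; step 16 is a side branch).

Steps most likely to fail

1. Step 12.
- Crowding next to C8 may slow the carbon nucleophile enough that attack drifts toward C7, which would erode or reverse the regioselectivity.
- The C7 aryl anion may be protonated before acyl transfer, giving plain arylation.
- Desilylation at the crowded C8 may lag behind sulfonyl transfer from the triflate.
- The fallback uses two cross-couplings in place of an aryne. It sets out from bromophenol 16. Triflation (Tf2O, pyridine, CH2Cl2) would give (1R,4S)-8-bromo-1-isopropyl-5,6-dimethoxy-4-methyltetralin-7-yl trifluoromethanesulfonate F1. A Negishi-type coupling of the Reformatsky reagent BrZnCH2CO2Me at the C–Br bond (Pd(dba)2, Q-Phos, THF) relies on a bulky monophosphine catalyst inserting into C–Br ahead of C–OTf. It would give methyl 2-[(1R,4S)-1-isopropyl-5,6-dimethoxy-4-methyl-7-(trifluoromethylsulfonyloxy)tetralin-8-yl]acetate F2. Methoxycarbonylation of the triflate (Pd(OAc)2, dppp, CO, MeOH, Et3N, DMSO, 70 °C) comes back to the route at 23.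

2. Step 8.
- Facial selectivity may be poor. The C4 methyl group is pushed pseudoaxial by the C5 methoxy group and shields the very face to which hydrogen must be delivered, so catalyst control may be eroded toward the cis isomer.
- The fallback brings in the carbon substituent last instead of hydrogen last. It sets out from tetralone 10. NaBH4 reduction (MeOH) would give (4S)-7-(benzyloxy)-5,6-dimethoxy-4-methyltetralin-1-ol F3, and either C1 epimer serves.
- Ionisation with BF3·OEt2 in the presence of K[CH2=C(CH3)BF3] (CH2Cl2, −78 to 0 °C) should attach the alkenyl group by axial attack on the p-alkoxybenzylic cation, anti to the pseudoaxial methyl group. This would give 1,4-trans-(4S)-7-(benzyloxy)-1-isopropenyl-5,6-dimethoxy-4-methyltetralin F4.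
- H2 over Pd/C then saturates the side-chain alkene and removes the benzyl group in one operation, coming back to the route at phenol 15.

3. Step 17.
- Proton exchange between the dianion and the more acidic product may stall the reaction.
- Conjugate addition to the cinnamoyl unit may compete.
- The second deprotonation may be incomplete, because the enolate has to flatten against the C1 region.
- The fallback replaces the acylation by an aldol addition followed by oxidation. It sets out from 28. The same dianion would be added at −78 °C to commercial (E)-3,4-dimethoxycinnamaldehyde, a faster 1,2-addition, to give the δ-hydroxy-β-keto lactone F5 as a mixture of carbinol epimers. Dess–Martin oxidation of the allylic alcohol comes back to the route at triketide lactone 33.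

Further compounds
F1 | step 12 | (1R,4S)-8-bromo-1-isopropyl-5,6-dimethoxy-4-methyltetralin-7-yl trifluoromethanesulfonate | CC(C)[C@H]1CC[C@H](C)c2c(OC)c(OC)c(OS(=O)(=O)C(F)(F)F)c(Br)c21
F2 | step 12 | methyl 2-[(1R,4S)-1-isopropyl-5,6-dimethoxy-4-methyl-7-(trifluoromethylsulfonyloxy)tetralin-8-yl]acetate | CC(C)[C@H]1CC[C@H](C)c2c(OC)c(OC)c(OS(=O)(=O)C(F)(F)F)c(CC(=O)OC)c21
F3 | step 8 | (4S)-7-(benzyloxy)-5,6-dimethoxy-4-methyltetralin-1-ol | OC1CC[C@H](C)c2c(OC)c(OC)c(OCc3ccccc3)cc21
F4 | step 8 | 1,4-trans-(4S)-7-(benzyloxy)-1-isopropenyl-5,6-dimethoxy-4-methyltetralin | C=C(C)[C@H]1CC[C@H](C)c2c(OC)c(OC)c(OCc3ccccc3)cc21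
F5 | step 17 | δ-hydroxy-β-keto lactone (aldol adduct of 28 and (E)-3,4-dimethoxycinnamaldehyde) | CC(C)[C@H]1CC[C@H](C)c2c(OC)c(OC)c3c(C(C(=O)CC(O)/C=C/c4ccc(OC)c(OC)c4)C(=O)OC3)c21
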